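**Plan**

- Numbering (plakortolide convention): C1 lactone C=O, C3 peroxy CH, C4 C(Me)–O(lactone), C5 ring CH2, C6 C(Me)(OO), C7–C14 chain. Enabling feature: C6 of the 1,2-dioxane is a masked ketone carbon, C5–C4 is the footprint of an isopropenyl group on C3, and the C1 carboxyl can reach C4 in a five-membered ring.
- Cuts: C5–C6 together with C4–O(lactone) in one cationic cascade; then O–C3 of the peroxide (oxa-Michael); then C13–C14 and C12–CH3 (carboalumination/benzylation), C11–C12 (acetylide), C6–CH3 (Grignard).
- Forward: (S)-citronellal → alkynol → (E)-trisubstituted alkene → methyl ketone → α-methoxy hydroperoxide. This is joined to a dienal through O–C3 and oxidised to the acid. The last step closes the 1,2-dioxane and then the γ-lactone in one operation.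
- Stereochemistry: C8 from (S)-citronellal; C3 from the (R)-diarylprolinol silyl ether catalyst; C4 from C3 through the cis ring fusion; C6 from the chair-like cyclisation (the least secure centre); the (E)-alkene from syn-carboalumination.

Key step: step 11

Remark: the facial sense in step 9 is assigned from the accepted shielding model of the (E)-iminium ion (attack anti to the diphenyl(silyloxy)methyl group).

**Step 1**
Reactants: 1 (S)-citronellal
Product: 2 (4S)-4,8-dimethylnon-7-en-2-ol (C2 epimers)
Conditions: MeMgBr, THF, 0 °C; aq. NH4Cl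
Reagents that add atoms: methylmagnesium bromide, C[Mg]Br
Why: Grignard addition to the aldehyde; the new carbinol centre forms unselectively and is erased by the oxidation in step 6, while C8 (β to the carbonyl) is untouched.

**Step 2**
Reactants: 2 (4S)-4,8-dimethylnon-7-en-2-ol
Product: 3 (4S)-4-methylheptane-1,6-diol
Conditions: O3, CH2Cl2/MeOH, −78 °C; then NaBH4, −78 °C to rt
Reagents that add atoms: ozone, O=[O+][O-]
Why: Ozonolysis of the trisubstituted alkene with reductive work-up removes the isopropylidene carbon as acetone and leaves a primary alcohol that is distinct from the secondary one.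

**Step 3**
Reactants: 3 (4S)-4-methylheptane-1,6-diol
Product: 4 (4S)-7-iodo-4-methylheptan-2-ol
Conditions: I2 (1.05 equiv), PPh3, imidazole, CH2Cl2, 0 °C
Reagents that add atoms: iodine, II
Why: Appel-type iodination (PPh3/I2/imidazole) is selective for the primary over the secondary hydroxyl.

**Step 4**
Reactants: 4 (4S)-7-iodo-4-methylheptan-2-ol
Product: 5 (4S)-4-methylnon-8-yn-2-ol
Conditions: LiC≡CH·H2NCH2CH2NH2 (3 equiv), DMSO, 0 °C to rt
Reagents that add atoms: lithium acetylide (ethylenediamine complex), [Li]C#C
Why: SN2 alkylation of the acetylide by the primary iodide; the excess reagent carries the free secondary alcohol as its alkoxide.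

**Step 5**
Reactants: 5 (4S)-4-methylnon-8-yn-2-ol; 6 benzyl bromide
Product: 8 (4S,8E)-4,8-dimethyl-10-phenyldec-8-en-2-ol, via (E)-alkenyldimethylalane 7 (not isolated)
Conditions: AlMe3 (3.5 equiv), Cp2ZrCl2 (0.25 equiv), CH2Cl2, 0 °C to rt; then 6, Pd(PPh3)4 (5 mol %), THF, rt; aq. NaOH/Rochelle salt
Reagents that add atoms: trimethylaluminium, C[Al](C)C
Why: Zirconium-catalysed syn-carboalumination (Negishi) puts methyl on the internal and aluminium on the terminal alkyne carbon, and Pd-catalysed cross-coupling of the alkenylalane with benzyl bromide goes with retention, so the (E)-trisubstituted alkene is fixed; the hydroxyl is masked in the flask as its aluminium alkoxide.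

**Step 6**
Reactants: 8 (4S,8E)-4,8-dimethyl-10-phenyldec-8-en-2-ol
Product: 9 (4S,8E)-4,8-dimethyl-10-phenyldec-8-en-2-one
Conditions: Dess–Martin periodinane, NaHCO3, CH2Cl2, rt
Reagents that add atoms: none
Why: Dess–Martin oxidation of the secondary alcohol to the methyl ketone under buffered conditions; the stereocentre is β to the carbonyl and cannot epimerise.

**Step 7**
Reactants: 9 (4S,8E)-4,8-dimethyl-10-phenyldec-8-en-2-one
Product: 11 (4S,8E)-2-hydroperoxy-2-methoxy-4,8-dimethyl-10-phenyldec-8-ene (C2 epimers), via dimethyl ketal 10 (not isolated)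
Conditions: HC(OMe)3, MeOH, PPTS (cat.), rt; evaporate; then H2O2 (anhydrous, in Et2O, 2 equiv), PPTS (cat.), 0 °C
Reagents that add atoms: trimethyl orthoformate, COC(OC)OC; hydrogen peroxide, OO
Why: Acid-catalysed ketalisation followed by acid-catalysed exchange of one methoxy group for hydrogen peroxide (perketal formation) gives the α-methoxy hydroperoxide; its new ketal centre forms unselectively and is erased when C6 is ionised in step 11.

**Step 8**
Reactants: 12 methacrolein; 13 (triphenylphosphoranylidene)acetaldehyde
Product: 14 (2E)-4-methylpenta-2,4-dienal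
Conditions: 12 (excess), toluene, 70 °C, sealed tube; used as a solution
Reagents that add atoms: none
Why: Wittig olefination with the stabilised formyl ylide gives the (E)-enal, and the excess of the more electrophilic methacrolein stops the homologation at the dienal.

**Step 9**
Reactants: 11 (4S,8E)-2-hydroperoxy-2-methoxy-4,8-dimethyl-10-phenyldec-8-ene; 14 (2E)-4-methylpenta-2,4-dienal
Product: 15 (3R)-3-{[(4S,8E)-2-methoxy-4,8-dimethyl-10-phenyldec-8-en-2-yl]peroxy}-4-methylpent-4-enal
Conditions: 14 (2 equiv), (R)-2-[diphenyl(trimethylsilyloxy)methyl]pyrrolidine (20 mol %), PhCO2H (20 mol %), toluene, 0 °C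
Reagents that add atoms: none
Why: Amine-catalysed enantioselective oxa-Michael addition of a hydroperoxide to an enal (iminium activation): the hydroperoxide oxygen adds 1,4 to the (E)-iminium ion on the face away from the diphenyl(silyloxy)methyl group of the (R)-catalyst, which sets (3R), and the acid co-catalyst protonates the enamine before it can close to an epoxide.

**Step 10**
Reactants: 15 (3R)-3-{[(4S,8E)-2-methoxy-4,8-dimethyl-10-phenyldec-8-en-2-yl]peroxy}-4-methylpent-4-enal
Product: 16 (3R)-3-{[(4S,8E)-2-methoxy-4,8-dimethyl-10-phenyldec-8-en-2-yl]peroxy}-4-methylpent-4-enoic acid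
Conditions: NaClO2, NaH2PO4, 2-methylbut-2-ene (excess), t-BuOH/H2O, 0 °C; used at once
Reagents that add atoms: sodium chlorite, [Na+].[O-]Cl=O
Why: Pinnick oxidation takes the aldehyde to the acid under buffered, weakly acidic conditions that avoid base-induced β-elimination of the peroxide, while 2-methylbut-2-ene scavenges HOCl and so protects both alkenes.

**Step 11**
Reactants: 16 (3R)-3-{[(4S,8E)-2-methoxy-4,8-dimethyl-10-phenyldec-8-en-2-yl]peroxy}-4-methylpent-4-enoic acid
Product: 18 plakortolide G, via trimethylsilyl ester 17 (not isolated)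
Conditions: N,O-bis(trimethylsilyl)acetamide (1.2 equiv), CH2Cl2, rt; then TMSOTf (0.2 equiv), −78 to −40 °C
Reagents that add atoms: none
Why: Proposed new method: TMSOTf removes the methoxy group of the mixed peroxyketal as Me3SiOMe to give a peroxycarbenium ion at C6, the CH2 terminus (C5) of the isopropenyl group adds to it, and the tertiary C4 cation is taken at once by the carbonyl oxygen of the silyl ester, which gives up Me3Si+ so that the Lewis acid turns over; the closest known reactions are the Lewis-acid-mediated additions of allylsilanes and alkenes to peroxycarbenium ions from monoperoxyketals and the Prins cyclisation ended by a carboxyl group. The 1,2-dioxane closes 6-endo-trig at the alkene (a Prins-type closure in which the second peroxide oxygen takes the place of a ring CH2), and the γ-lactone closes by five-membered capture of the planar C4 cation. C4 is set by C3, because the two-atom arm can reach the cation only on its own face and so gives the cis-fused bicycle. C6 is set by the face of the peroxycarbenium ion that C5 takes: the chair with the C3 arm and the larger branched chain equatorial and the C6 methyl axial, on the side of the incoming lactone oxygen, gives (6R), but methyl and chain differ little, so this selectivity should be modest and the (6S) epimer, a diastereomer, is removed by chromatography. The step needs ionisation of C–OMe in preference to O–O or allylic C3–O heterolysis and attack by the nearby 1,1-disubstituted alkene in preference to the remote trisubstituted one; the low temperature, the silyl Lewis acid that seeks the ketal oxygen, and a six- against an eight-membered transition state secure this. The carboxyl group is carried as its trimethylsilyl ester so that no proton acid is set free.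

**Compound list**

1 | (S)-citronellal, (3S)-3,7-dimethyloct-6-enal | CC(C)=CCC[C@H](C)CC=O | starting material
2 | (4S)-4,8-dimethylnon-7-en-2-ol (C2 epimers) | CC(C)=CCC[C@H](C)CC(C)O | intermediate
3 | (4S)-4-methylheptane-1,6-diol (C6 epimers) | OCCC[C@H](C)CC(C)O | intermediate
4 | (4S)-7-iodo-4-methylheptan-2-ol | ICCC[C@H](C)CC(C)O | intermediate
5 | (4S)-4-methylnon-8-yn-2-ol | C#CCCC[C@H](C)CC(C)O | intermediate
6 | benzyl bromide | BrCc1ccccc1 | starting material
7 | (E)-alkenyldimethylalane of 5 (syn-carboalumination product, hydroxyl as O–AlMe2) | C/C(=C\[Al](C)C)CCC[C@H](C)CC(C)O[Al](C)C | intermediate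
8 | (4S,8E)-4,8-dimethyl-10-phenyldec-8-en-2-ol | C/C(=C\Cc1ccccc1)CCC[C@H](C)CC(C)O | intermediate
9 | (4S,8E)-4,8-dimethyl-10-phenyldec-8-en-2-one | C/C(=C\Cc1ccccc1)CCC[C@H](C)CC(C)=O | intermediate
10 | (4S,8E)-2,2-dimethoxy-4,8-dimethyl-10-phenyldec-8-ene | C/C(=C\Cc1ccccc1)CCC[C@H](C)CC(C)(OC)OC | intermediate
11 | (4S,8E)-2-hydroperoxy-2-methoxy-4,8-dimethyl-10-phenyldec-8-ene (C2 epimers) | C/C(=C\Cc1ccccc1)CCC[C@H](C)CC(C)(OC)OO | intermediate
12 | methacrolein, 2-methylprop-2-enal | CC(=C)C=O | starting material
13 | (triphenylphosphoranylidene)acetaldehyde | O=CC=P(c1ccccc1)(c1ccccc1)c1ccccc1 | starting material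
14 | (2E)-4-methylpenta-2,4-dienal | CC(=C)/C=C/C=O | intermediate
15 | (3R)-3-{[(4S,8E)-2-methoxy-4,8-dimethyl-10-phenyldec-8-en-2-yl]peroxy}-4-methylpent-4-enal | C/C(=C\Cc1ccccc1)CCC[C@H](C)CC(C)(OC)OO[C@H](CC=O)C(C)=C | intermediate
16 | (3R)-3-{[(4S,8E)-2-methoxy-4,8-dimethyl-10-phenyldec-8-en-2-yl]peroxy}-4-methylpent-4-enoic acid | C/C(=C\Cc1ccccc1)CCC[C@H](C)CC(C)(OC)OO[C@H](CC(=O)O)C(C)=C | intermediate
17 | trimethylsilyl ester of 16 | C/C(=C\Cc1ccccc1)CCC[C@H](C)CC(C)(OC)OO[C@H](CC(=O)O[Si](C)(C)C)C(C)=C | intermediate
18 | plakortolide G, (3R,4aR,7aR)-3-[(2S,6E)-2,6-dimethyl-8-phenyloct-6-en-1-yl]-3,4a-dimethyltetrahydro-3H-furo[3,2-c][1,2]dioxin-6(4H)-one; (3R,4R,6R,8S) in plakortolide numbering | C/C(=C\Cc1ccccc1)CCC[C@H](C)C[C@]1(C)C[C@@]2(C)OC(=O)C[C@H]2OO1 | target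

**Step count and risks**

Total step count: 11. Longest linear sequence: 10 steps (steps 1–7, 9, 10 and 11, from 1).

Steps most likely to fail:

1. Step 11 (proposed new method). Heterolysis of the O–O or allylic C–O bond (Hock-type fragmentation) may outrun ketal ionisation. The C4 cation may lose a proton before the carboxyl group closes. Facial selectivity at C6 may be low or inverted, because the C3 arm can turn axial to escape allylic strain with the C4 methyl group. The fallback uses the established allylsilane termination of peroxycarbenium ions, then iodolactonisation and radical deiodination; it sets out from 11 and 13 and comes back at 18. Commercial 2-[(trimethylsilyl)methyl]prop-2-en-1-ol would be oxidised (MnO2, CH2Cl2) to 2-[(trimethylsilyl)methyl]prop-2-enal F1, which with 13 should give (2E)-4-[(trimethylsilyl)methyl]penta-2,4-dienal F2. Peroxidation with 11 as in step 9 should give the (3R)-peroxy aldehyde F3, and Pinnick oxidation the acid F4. TMSOTf at −78 °C should then trigger the intramolecular Hosomi–Sakurai reaction, the β-silyl cation losing silicon to give the 4-methylidene-1,2-dioxane acid F5, at which stage the C6 epimers would be separated. Iodolactonisation (I2, NaHCO3, MeCN) should close the cis-fused iodomethyl lactone F6 at the tertiary carbon, and radical reduction (Bu3SnH, AIBN, benzene, 60 °C) should turn CH2I into CH3 and give 18.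

2. Step 9. The β-peroxy enamine may collapse to the epoxide with loss of the hemiketal oxide, the hydroperoxide may add 1,6 at the terminal CH2 of the dienal, or the bulky hydroperoxide may give poor facial selectivity. The fallback makes the hydroperoxide on the small fragment and joins the halves by ketal exchange; it sets out from 10 and comes back at 18. Commercial 4-methylpent-3-enoic acid would be converted (Boc2O, DMAP, t-BuOH) into tert-butyl 4-methylpent-3-enoate F7. A Schenck ene reaction with singlet oxygen (O2, tetraphenylporphyrin, hν, CH2Cl2, 0 °C) should give racemic tert-butyl 3-hydroperoxy-4-methylpent-4-enoate F8, which would be freed from its regioisomer on silica. Resolution on a chiral stationary phase should give tert-butyl (3R)-3-hydroperoxy-4-methylpent-4-enoate F9. PPTS-catalysed exchange with ketal 10 (CH2Cl2, rt) should give the mixed peroxyketal F10, which under TMSOTf (cat.), CH2Cl2, −78 °C should cyclise as in step 11, the tert-butyl group leaving as isobutene, to give 18.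

3. Step 7. Exchange may run on to the geminal dihydroperoxide or stop short, so that a mixture forms. The fallback replaces the equilibrium exchange by an addition; it sets out from 10 and comes back at 11. Elimination of methanol from 10 (TMSOTf, i-Pr2NEt, CH2Cl2, −20 °C) should give the methyl enol ether (4S,8E)-2-methoxy-4,8-dimethyl-10-phenyldeca-1,8-diene F11, and Markovnikov addition of one equivalent of H2O2 (PPTS cat., Et2O, 0 °C) to it should give 11.

**Further compounds**

F1 | step 11 | 2-[(trimethylsilyl)methyl]prop-2-enal | C[Si](C)(C)CC(=C)C=O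
F2 | step 11 | (2E)-4-[(trimethylsilyl)methyl]penta-2,4-dienal | C[Si](C)(C)CC(=C)/C=C/C=O
F3 | step 11 | (3R)-3-{[(4S,8E)-2-methoxy-4,8-dimethyl-10-phenyldec-8-en-2-yl]peroxy}-4-[(trimethylsilyl)methyl]pent-4-enal | C/C(=C\Cc1ccccc1)CCC[C@H](C)CC(C)(OC)OO[C@H](CC=O)C(=C)C[Si](C)(C)C
F4 | step 11 | (3R)-3-{[(4S,8E)-2-methoxy-4,8-dimethyl-10-phenyldec-8-en-2-yl]peroxy}-4-[(trimethylsilyl)methyl]pent-4-enoic acid | C/C(=C\Cc1ccccc1)CCC[C@H](C)CC(C)(OC)OO[C@H](CC(=O)O)C(=C)C[Si](C)(C)C
F5 | step 11 | 2-[(3R,6R)-6-[(2S,6E)-2,6-dimethyl-8-phenyloct-6-en-1-yl]-6-methyl-4-methylidene-1,2-dioxan-3-yl]acetic acid | C/C(=C\Cc1ccccc1)CCC[C@H](C)C[C@]1(C)CC(=C)[C@@H](CC(=O)O)OO1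
F6 | step 11 | C4-iodomethyl analogue of 18 (same configuration) | C/C(=C\Cc1ccccc1)CCC[C@H](C)C[C@]1(C)C[C@@]2(CI)OC(=O)C[C@H]2OO1
F7 | step 9 | tert-butyl 4-methylpent-3-enoate | CC(C)=CCC(=O)OC(C)(C)C
F8 | step 9 | racemic tert-butyl 3-hydroperoxy-4-methylpent-4-enoate | CC(=C)C(CC(=O)OC(C)(C)C)OO
F9 | step 9 | tert-butyl (3R)-3-hydroperoxy-4-methylpent-4-enoate | CC(=C)[C@@H](CC(=O)OC(C)(C)C)OO
F10 | step 9 | tert-butyl (3R)-3-{[(4S,8E)-2-methoxy-4,8-dimethyl-10-phenyldec-8-en-2-yl]peroxy}-4-methylpent-4-enoate | C/C(=C\Cc1ccccc1)CCC[C@H](C)CC(C)(OC)OO[C@H](CC(=O)OC(C)(C)C)C(C)=C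
F11 | step 7 | (4S,8E)-2-methoxy-4,8-dimethyl-10-phenyldeca-1,8-diene | C/C(=C\Cc1ccccc1)CCC[C@H](C)CC(=C)OC
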